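## Retrosynthetic overview
1. The target comes from its 5,4'-bis-MOM ether by one acidic deprotection.
2. Ring C (the C2–C3 bond and both stereocentres) comes from an asymmetric ring contraction of a racemic seven-membered 2-aryl-1,3-benzodioxepin-5-one. This is a net 1,2 O→C shift of the acetal carbon.
3. The seven-membered ring comes from acetalisation of a ring A 2-hydroxyacetyl-phenol with O-MOM-vanillin (ring B).
4. The ring A piece comes from resorcinol by C2 lithiation/prenylation, C5 C–H borylation/oxidation, and a second lithiation with acylation by glycolic acid acetonide. The ring B piece comes from catechol, MeI and glyoxylic acid.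
5. Ring order: rings A and B are bought as benzene rings. The dioxepinone ring is closed first and is then contracted to ring C.

Assumption: the sense of induction in step 11 cannot be predicted with certainty, so the enantiomer of the catalyst that gives the (2R,3R) series is fixed in a first run and the route is written for it; THP acetal carbons are stereorandom and are drawn without descriptors.

## Route

Step 1
Reactants: 1 resorcinol
Product: 2 1,3-bis(tetrahydropyran-2-yloxy)benzene
Conditions: DHP (2.5 equiv), PPTS (5 mol %), CH2Cl2, rt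
Reagents that add atoms: 3,4-dihydro-2H-pyran, C1=COCCC1
Why: Acid-catalysed addition of both phenols to the enol ether (THP acetal formation) gives a group that directs lithiation and later falls off under much milder acid than MOM.

Step 2
Reactants: 2 1,3-bis(tetrahydropyran-2-yloxy)benzene; 3 prenyl bromide
Product: 5 2-(3-methylbut-2-enyl)-1,3-bis(tetrahydropyran-2-yloxy)benzene, via 2-lithioarene 4 (not isolated)
Conditions: n-BuLi (1.1 equiv), THF, 0 °C → rt; then 3, −78 °C → rt
Reagents that add atoms: n-butyllithium, [Li]CCCC (lithium of 4 only)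
Why: In this directed ortho-metalation the two acetal oxygens steer n-BuLi to C2, and SN2 attack on the primary allylic bromide places the prenyl group between the future O1 and O7.

Step 3
Reactants: 5 2-(3-methylbut-2-enyl)-1,3-bis(tetrahydropyran-2-yloxy)benzene
Product: 7 4-(3-methylbut-2-enyl)-3,5-bis(tetrahydropyran-2-yloxy)phenol, via aryl pinacol boronate 6 (not isolated)
Conditions: [Ir(OMe)(cod)]2 (1.5 mol %), dtbpy (3 mol %), B2pin2 (0.6 equiv), THF, 70 °C; then 30% H2O2, aq NaOH, 0 °C
Reagents that add atoms: hydrogen peroxide, OO (phenol oxygen of 7); bis(pinacolato)diboron, CC1(C)OB(OC1(C)C)B1OC(C)(C)C(C)(C)O1 (Bpin group of 6 only)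
Why: Sterically governed iridium-catalysed C–H borylation hits the only C–H without an ortho neighbour, and boronate oxidation gives a mirror-symmetric phenol, while the hindered trisubstituted alkene resists both hydroboration and basic peroxide.

Step 4
Reactants: 7 4-(3-methylbut-2-enyl)-3,5-bis(tetrahydropyran-2-yloxy)phenol
Product: 8 5-(methoxymethoxy)-2-(3-methylbut-2-enyl)-1,3-bis(tetrahydropyran-2-yloxy)benzene
Conditions: NaH, MOMCl, THF/DMF, 0 °C → rt
Reagents that add atoms: chloromethyl methyl ether, COCCl
Why: Williamson-type O-alkylation blocks the future O5 with a group that survives THP removal, so that later only O1 can close the heterocycle and the 8-prenyl pattern is fixed.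

Step 5
Reactants: 8 5-(methoxymethoxy)-2-(3-methylbut-2-enyl)-1,3-bis(tetrahydropyran-2-yloxy)benzene; 9 2,2-dimethyl-1,3-dioxolan-4-one
Product: 11 2-hydroxy-1-[6-(methoxymethoxy)-3-(3-methylbut-2-enyl)-2,4-bis(tetrahydropyran-2-yloxy)phenyl]ethanone, via aryllithium 10 (not isolated)
Conditions: n-BuLi (1.1 equiv), THF, −10 °C; inverse addition to 9 (1.5 equiv), −78 → −30 °C; aq NH4Cl
Reagents that add atoms: n-butyllithium, [Li]CCCC (lithium of 10 only)
Why: Directed ortho-metalation at either of the two equivalent C–H positions (each flanked by OMOM and OTHP) is followed by nucleophilic acyl substitution on the lactone, whose adduct sheds acetone to give the free α-hydroxy ketone, which is too hindered for a second addition.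

Step 6
Reactants: 11 2-hydroxy-1-[6-(methoxymethoxy)-3-(3-methylbut-2-enyl)-2,4-bis(tetrahydropyran-2-yloxy)phenyl]ethanone
Product: 12 1-[2,4-dihydroxy-6-(methoxymethoxy)-3-(3-methylbut-2-enyl)phenyl]-2-hydroxyethanone
Conditions: PPTS (10 mol %), MeOH, rt
Reagents that add atoms: none
Why: Transacetalisation to methanol removes the very labile aryl THP acetals, while the aryl MOM ether and the prenyl group are inert to this weak acid.

Step 7
Reactants: 13 catechol
Product: 14 guaiacol
Conditions: MeI (1.0 equiv), K2CO3 (1.0 equiv), acetone, reflux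
Reagents that add atoms: iodomethane, CI
Why: Williamson mono-etherification with one equivalent of base and MeI gives guaiacol, and catechol and veratrole are removed by base extraction and distillation.

Step 8
Reactants: 14 guaiacol; 15 glyoxylic acid
Product: 17 vanillin, via vanillylmandelic acid 16 (not isolated)
Conditions: 15 (50% aq), NaOH, H2O, 0 °C → rt; then CuSO4 (5 mol %), air, 95 °C; H2SO4 to pH 3
Reagents that add atoms: none
Why: Electrophilic aromatic hydroxyalkylation of the phenolate para to O− is followed by aerobic oxidative decarboxylation of the mandelic acid, with divalent copper as electron shuttle.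

Step 9
Reactants: 17 vanillin
Product: 18 3-methoxy-4-(methoxymethoxy)benzaldehyde
Conditions: MOMCl, K2CO3, acetone, 0 °C → rt
Reagents that add atoms: chloromethyl methyl ether, COCCl
Why: Williamson-type O-alkylation caps the 4'-OH, which prevents para-quinone-methide formation and the C2 epimerisation it would cause in steps 10 and 11.

Step 10
Reactants: 12 1-[2,4-dihydroxy-6-(methoxymethoxy)-3-(3-methylbut-2-enyl)phenyl]-2-hydroxyethanone; 18 3-methoxy-4-(methoxymethoxy)benzaldehyde
Product: 20 (±)-8-hydroxy-2-[3-methoxy-4-(methoxymethoxy)phenyl]-6-(methoxymethoxy)-9-(3-methylbut-2-enyl)-2H-1,3-benzodioxepin-5(4H)-one, via dimethyl acetal 19 (not isolated)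
Conditions: 18, HC(OMe)3, PPTS (10 mol %), MeOH, rt, evaporate; then 12, PhMe, 5 Å MS, 60 °C; Et3N quench, Et3N-washed silica
Reagents that add atoms: trimethyl orthoformate, COC(OC)OC (methoxy groups of 19 only)
Why: In this acid-catalysed transacetalisation the electron-rich dimethyl acetal ionises easily, O3–H and O1–H add in turn, and uptake of MeOH by the sieves pulls the equilibrium to the seven-membered mixed acetal, whose racemic centre is erased in step 11.

Step 11
Reactants: 20 (±)-8-hydroxy-2-[3-methoxy-4-(methoxymethoxy)phenyl]-6-(methoxymethoxy)-9-(3-methylbut-2-enyl)-2H-1,3-benzodioxepin-5(4H)-one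
Product: 22 (2R,3R)-3,7-dihydroxy-2-[3-methoxy-4-(methoxymethoxy)phenyl]-5-(methoxymethoxy)-8-(3-methylbut-2-enyl)chroman-4-one, via oxocarbenium enediol ion pair 21 (not isolated)
Conditions: N-triflyl phosphoramide of 3,3'-bis(2,4,6-triisopropylphenyl)-BINOL (10 mol %, with the enantiomer chosen for (2R,3R)-22), 4 Å MS, PhMe (0.02 M), −20 °C → rt
Reagents that add atoms: none
Why: Proposed new method: an enantioselective Brønsted-acid-catalysed ring contraction of a cyclic keto acetal by a net 1,2 O→C shift of the acetal carbon, in which the acid protonates the more basic alkyl oxygen O3, the C2–O3 bond ionises with push from O1 and the 4-alkoxyaryl group (this erases the racemic acetal centre, so both enantiomers of 20 converge), the freed 2-hydroxyacetyl arm tautomerises to the (Z)-enediol with help from the basic P=O/S=O sites of the counter-anion, and enediol carbon C3 closes on the oxocarbenium carbon inside the chiral contact ion pair 21 by a 6-(enolendo)-endo-trig aldol-type attack through a half-chair with aryl and OH pseudo-equatorial, which forms C2–C3, sets (2R) under catalyst control and sets (3R) as its trans partner (any cis isomer drains to trans through the same enediol); C2–O1 ionisation is reversible and unproductive, 5-endo closure at C4 is geometrically disfavoured, and trading C–O/C–H for C–C/O–H bonds plus loss of medium-ring strain makes the step downhill; the closest known reaction types are the Petasis–Ferrier rearrangement, the acetal [1,2]-Wittig rearrangement, the boron-enolate 1,2-shift of O-benzyl glycolates and the phosphoric-acid-catalysed aza-Petasis–Ferrier rearrangement, none of which has been run as a catalytic asymmetric 1,2-shift or as a seven-to-six ring contraction.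

Step 12
Reactants: 22 (2R,3R)-3,7-dihydroxy-2-[3-methoxy-4-(methoxymethoxy)phenyl]-5-(methoxymethoxy)-8-(3-methylbut-2-enyl)chroman-4-one
Product: 23 (2R,3R)-3,5,7-trihydroxy-2-(4-hydroxy-3-methoxyphenyl)-8-(3-methylbut-2-enyl)chroman-4-one
Conditions: 3 M aq HCl/MeOH (1:4), 40 °C
Reagents that add atoms: none
Why: Acid-catalysed acetal methanolysis removes both MOM groups under conditions standard for prenylated flavonoids, and the mild temperature keeps the prenyl group from cyclising onto O7 and leaves C2 and C3 untouched.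

## Compound list
1 | resorcinol | Oc1cccc(O)c1 | starting material
2 | 1,3-bis(tetrahydropyran-2-yloxy)benzene | c1cc(OC2CCCCO2)cc(OC2CCCCO2)c1 | intermediate
3 | prenyl bromide (1-bromo-3-methylbut-2-ene) | CC(C)=CCBr | starting material
4 | 2-lithio-1,3-bis(tetrahydropyran-2-yloxy)benzene | [Li]c1c(OC2CCCCO2)cccc1OC1CCCCO1 | intermediate
5 | 2-(3-methylbut-2-enyl)-1,3-bis(tetrahydropyran-2-yloxy)benzene | CC(C)=CCc1c(OC2CCCCO2)cccc1OC1CCCCO1 | intermediate
6 | 2-[4-(3-methylbut-2-enyl)-3,5-bis(tetrahydropyran-2-yloxy)phenyl]-4,4,5,5-tetramethyl-1,3,2-dioxaborolane | CC(C)=CCc1c(OC2CCCCO2)cc(B3OC(C)(C)C(C)(C)O3)cc1OC1CCCCO1 | intermediate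
7 | 4-(3-methylbut-2-enyl)-3,5-bis(tetrahydropyran-2-yloxy)phenol | CC(C)=CCc1c(OC2CCCCO2)cc(O)cc1OC1CCCCO1 | intermediate
8 | 5-(methoxymethoxy)-2-(3-methylbut-2-enyl)-1,3-bis(tetrahydropyran-2-yloxy)benzene | COCOc1cc(OC2CCCCO2)c(CC=C(C)C)c(OC2CCCCO2)c1 | intermediate
9 | 2,2-dimethyl-1,3-dioxolan-4-one (glycolic acid acetonide) | CC1(C)OCC(=O)O1 | starting material
10 | aryllithium from 8 (Li between OMOM and OTHP) | [Li]c1c(OCOC)cc(OC2CCCCO2)c(CC=C(C)C)c1OC1CCCCO1 | intermediate
11 | 2-hydroxy-1-[6-(methoxymethoxy)-3-(3-methylbut-2-enyl)-2,4-bis(tetrahydropyran-2-yloxy)phenyl]ethanone | OCC(=O)c1c(OCOC)cc(OC2CCCCO2)c(CC=C(C)C)c1OC1CCCCO1 | intermediate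
12 | 1-[2,4-dihydroxy-6-(methoxymethoxy)-3-(3-methylbut-2-enyl)phenyl]-2-hydroxyethanone | OCC(=O)c1c(OCOC)cc(O)c(CC=C(C)C)c1O | intermediate
13 | catechol | Oc1ccccc1O | starting material
14 | guaiacol | COc1ccccc1O | intermediate
15 | glyoxylic acid | O=CC(=O)O | starting material
16 | (±)-vanillylmandelic acid | COc1cc(C(O)C(=O)O)ccc1O | intermediate
17 | vanillin | COc1cc(C=O)ccc1O | intermediate
18 | 3-methoxy-4-(methoxymethoxy)benzaldehyde | COCOc1ccc(C=O)cc1OC | intermediate
19 | 4-(dimethoxymethyl)-2-methoxy-1-(methoxymethoxy)benzene | COCOc1ccc(C(OC)OC)cc1OC | intermediate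
20 | (±)-8-hydroxy-2-[3-methoxy-4-(methoxymethoxy)phenyl]-6-(methoxymethoxy)-9-(3-methylbut-2-enyl)-2H-1,3-benzodioxepin-5(4H)-one | COCOc1ccc(C2OCC(=O)c3c(OCOC)cc(O)c(CC=C(C)C)c3O2)cc1OC | intermediate
21 | ring-opened (E)-aryloxocarbenium (Z)-enediol cation, ion-paired with the catalyst anion | COCOc1ccc(/C=[O+]/c2c(CC=C(C)C)c(O)cc(OCOC)c2/C(O)=C/O)cc1OC | intermediate
22 | (2R,3R)-3,7-dihydroxy-2-[3-methoxy-4-(methoxymethoxy)phenyl]-5-(methoxymethoxy)-8-(3-methylbut-2-enyl)chroman-4-one | COc1cc([C@H]2Oc3c(CC=C(C)C)c(O)cc(OCOC)c3C(=O)[C@@H]2O)ccc1OCOC | intermediate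
23 | (2R,3R)-3,5,7-trihydroxy-2-(4-hydroxy-3-methoxyphenyl)-8-(3-methylbut-2-enyl)chroman-4-one | COc1cc([C@H]2Oc3c(CC=C(C)C)c(O)cc(O)c3C(=O)[C@@H]2O)ccc1O | target

## Step count and risks
Total steps: 12. Longest linear sequence: 9 (steps 1–6, then 10–12). The ring B branch is steps 7–9.

**Step 11 (the new step).**
- Risks: enolisation of the freed hydroxyacetyl arm may be slow. The oxocarbenium ion may benzylate ring A of a second molecule. The ee may be modest, or may erode through re-ionisation of C2–O1.
- Fallback: it uses known chemistry, sets out from 8 and comes back at 22. Compound 8 is lithiated to 10 as in step 5 and quenched with N-methoxy-N-methylacetamide to give the methyl ketone 1-[6-(methoxymethoxy)-3-(3-methylbut-2-enyl)-2,4-bis(tetrahydropyran-2-yloxy)phenyl]ethanone F1. Claisen–Schmidt condensation with 18 (KOH, EtOH, rt) gives the (E)-chalcone F2. Juliá–Colonna epoxidation (poly-L-leucine, urea–H2O2, DBU, THF) gives the (2R,3S)-trans-epoxy ketone F3. PPTS in MeOH at 40 °C removes both THP groups to give the 2',4'-dihydroxy epoxy ketone F4. Its O1–H then opens the epoxide in the same flask at the benzylic carbon (6-endo, with inversion) to give 22.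

**Step 10.**
- Risks: the phenol O1–H is hydrogen-bonded to the ketone and the ring is seven-membered, so the equilibrium may lie on the wrong side. The mixed acetal may also not survive isolation.
- Fallback: it sets out from 12 and comes back at 20, and it replaces the equilibrium process by an irreversible silyl-transfer acetalisation. Compound 12 is persilylated (TMSCl, imidazole, CH2Cl2) to the tris(trimethylsilyl) ether F5. This is joined with 18 under Noyori conditions (TMSOTf 5 mol %, CH2Cl2, −78 °C) to give the 8-O-trimethylsilyl dioxepinone F6. Brief K2CO3/MeOH frees O7–H and gives 20.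

**Step 5.**
- Risks: n-BuLi may deprotonate the benzylic/allylic CH2 of the prenyl group instead of the ring. The hindered aryllithium may enolise lactone 9 instead of adding to it.
- Fallback: it sets out from 7 and comes back at 12. It replaces deprotonation by halogen–metal exchange and the lactone by a Weinreb amide. Compound 7 is mono-iodinated ortho to the free OH (NIS, CH2Cl2, −40 °C) to give the iodophenol F7. Protection (NaH, MOMCl) gives the iodo MOM ether F8. Iodine–lithium exchange (n-BuLi, THF, −78 °C) gives 10. Addition of N-methoxy-N-methyl-2-(tetrahydropyran-2-yloxy)acetamide gives the tris-THP keto ether F9. The conditions of step 6 (PPTS, MeOH) then remove all three THP groups to give 12.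

## Further compounds
F1 | step 11 | 1-[6-(methoxymethoxy)-3-(3-methylbut-2-enyl)-2,4-bis(tetrahydropyran-2-yloxy)phenyl]ethanone | CC(=O)c1c(OCOC)cc(OC2CCCCO2)c(CC=C(C)C)c1OC1CCCCO1
F2 | step 11 | (E)-3-[3-methoxy-4-(methoxymethoxy)phenyl]-1-[6-(methoxymethoxy)-3-(3-methylbut-2-enyl)-2,4-bis(tetrahydropyran-2-yloxy)phenyl]prop-2-en-1-one | O=C(/C=C/c1ccc(OCOC)c(OC)c1)c1c(OCOC)cc(OC2CCCCO2)c(CC=C(C)C)c1OC1CCCCO1
F3 | step 11 | (2R,3S)-trans-2,3-epoxide of F2 | O=C(c1c(OCOC)cc(OC2CCCCO2)c(CC=C(C)C)c1OC1CCCCO1)[C@@H]1O[C@H]1c1ccc(OCOC)c(OC)c1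
F4 | step 11 | (2R,3S)-trans-epoxy ketone with free 2'- and 4'-OH | O=C(c1c(OCOC)cc(O)c(CC=C(C)C)c1O)[C@@H]1O[C@H]1c1ccc(OCOC)c(OC)c1
F5 | step 10 | tris(trimethylsilyl) ether of 12 | C[Si](C)(C)OCC(=O)c1c(OCOC)cc(O[Si](C)(C)C)c(CC=C(C)C)c1O[Si](C)(C)C
F6 | step 10 | (±)-8-O-trimethylsilyl ether of 20 | COCOc1ccc(C2OCC(=O)c3c(OCOC)cc(O[Si](C)(C)C)c(CC=C(C)C)c3O2)cc1OC
F7 | step 5 | 2-iodo-4-(3-methylbut-2-enyl)-3,5-bis(tetrahydropyran-2-yloxy)phenol | CC(C)=CCc1c(OC2CCCCO2)cc(O)c(I)c1OC1CCCCO1
F8 | step 5 | 4-iodo-5-(methoxymethoxy)-2-(3-methylbut-2-enyl)-1,3-bis(tetrahydropyran-2-yloxy)benzene | CC(C)=CCc1c(OC2CCCCO2)cc(OCOC)c(I)c1OC1CCCCO1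
F9 | step 5 | 1-[6-(methoxymethoxy)-3-(3-methylbut-2-enyl)-2,4-bis(tetrahydropyran-2-yloxy)phenyl]-2-(tetrahydropyran-2-yloxy)ethanone | O=C(COC1CCCCO1)c1c(OCOC)cc(OC2CCCCO2)c(CC=C(C)C)c1OC1CCCCO1
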